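**Plan**
- Retrosynthesis: ring C is cut at O1–C2 and at both ring bonds of the C4 carbonyl carbon, giving a ring A ortho-iodophenol, CO and the ring B arylacetylene. The prenyl C=C is cut next (Wittig), then the benzylic CH2–CH bond of the lavandulyl group together with a temporary aryl ester C–O bond.
- Enabling feature: C6 of ring A carries the lavandulyl CH2 between the C5 and C7 oxygens, so this CH2 is the exocyclic carbon of an ortho-quinone methide. The olefinic CH of the prenyl arm, two carbons beyond the stereocentre, can enter as the acyl carbon of an enal whose β-carbon becomes the stereocentre.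
- Forward: ring A comes from 2,4,6-trihydroxybenzaldehyde. Step 6 joins it to the dienal and closes a temporary seven-membered lactone, which reduction and Wittig olefination open to the lavandulyl phenol. Ring C is closed last (step 14) with ring B already on the alkyne.
- Stereochemistry: the single stereocentre is set in step 6 by a chiral triazolylidene carbene. It never becomes α to a carbonyl afterwards.

Key step: step 6

Remark: the sense of induction of the aminoindanol-derived triazolium salt with this substrate pair is assumed by analogy, so the antipode of the precatalyst (both are commercial) that delivers the (4R)-lactone 10 is the one to use.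

**Step 1**
Reactants: 1 2,4,6-trihydroxybenzaldehyde
Product: 2 2,6-dihydroxy-4-(triisopropylsilyloxy)benzaldehyde
Conditions: i-Pr3SiCl (1.05 equiv), imidazole, DMF, 0 °C
Reagents that add atoms: chlorotriisopropylsilane, CC(C)[Si](Cl)(C(C)C)C(C)C
Why: Silyl ether formation; the 4-hydroxyl, para to the aldehyde, is the most acidic and the only one not held in a hydrogen bond to the carbonyl, so one equivalent of the bulky chlorosilane should take it selectively.

**Step 2**
Reactants: 2 2,6-dihydroxy-4-(triisopropylsilyloxy)benzaldehyde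
Product: 3 2-hydroxy-6-(methoxymethoxy)-4-(triisopropylsilyloxy)benzaldehyde
Conditions: MOMCl (1.1 equiv), i-Pr2NEt, CH2Cl2, 0 °C → rt
Reagents that add atoms: chloromethyl methyl ether, COCCl
Why: Williamson-type MOM ether formation; once one ortho hydroxyl is etherified the other stays chelated to the aldehyde oxygen and reacts much more slowly, the bias that allows partial MOM protection of polyhydroxybenzaldehydes.

**Step 3**
Reactants: 3 2-hydroxy-6-(methoxymethoxy)-4-(triisopropylsilyloxy)benzaldehyde
Product: 4 2-(hydroxymethyl)-3-(methoxymethoxy)-5-(triisopropylsilyloxy)phenol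
Conditions: NaBH4, THF/MeOH, 0 °C, short contact time
Reagents that add atoms: none
Why: Borohydride reduction of an aryl aldehyde; low temperature and short contact time are meant to stop at the benzylic alcohol before borate-assisted loss of the hydroxyl sets in, and the MOM acetal and silyl ether are inert.

**Step 4**
Reactants: 4 2-(hydroxymethyl)-3-(methoxymethoxy)-5-(triisopropylsilyloxy)phenol
Product: 5 3-(methoxymethoxy)-2-[(4-methylbenzenesulfonyl)methyl]-5-(triisopropylsilyloxy)phenol
Conditions: sodium p-toluenesulfinate (3 equiv), AcOH, THF/H2O, 0 °C → rt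
Reagents that add atoms: sodium p-toluenesulfinate, Cc1ccc(cc1)S(=O)[O-].[Na+]
Why: Acid-promoted substitution of an electron-rich ortho-hydroxybenzyl alcohol by a sulfinate (sulfone synthesis through a benzylic cation or quinone methide, S-alkylation being the thermodynamic outcome); acetic acid should suffice for this triply donor-activated position and is too weak to cleave the MOM acetal or the silyl ether.

**Step 5**
Reactants: 6 methacrolein (3 equiv); 7 (triphenylphosphoranylidene)acetaldehyde
Product: 8 (2E)-4-methylpenta-2,4-dienal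
Conditions: CH2Cl2, 40 °C, sealed vessel; distilled and kept cold as a stabilised solution (BHT)
Reagents that add atoms: none
Why: Wittig reaction of a stabilised formylmethylene ylide, which gives the E enal; the excess of the more electrophilic methacrolein keeps a second homologation of the dienal down.

**Step 6**
Reactants: 5 3-(methoxymethoxy)-2-[(4-methylbenzenesulfonyl)methyl]-5-(triisopropylsilyloxy)phenol; 8 (2E)-4-methylpenta-2,4-dienal (2 equiv)
Product: 10 (4R)-6-(methoxymethoxy)-4-(prop-1-en-2-yl)-8-(triisopropylsilyloxy)-4,5-dihydro-1-benzoxepin-2(3H)-one, via ortho-quinone methide 9 (not isolated)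
Conditions: cis-1-amino-2-indanol-derived N-mesityl triazolium tetrafluoroborate (15 mol %), Cs2CO3 (1.5 equiv), THF, 4 Å MS, 0 °C → rt
Reagents that add atoms: none
Why: Cs2CO3 deprotonates phenol 5, whose phenoxide expels p-toluenesulfinate by 1,4-elimination to give quinone methide 9, and it also frees the triazolylidene, which adds to the aldehyde of 8 to form the Breslow intermediate (a homoenolate equivalent). The β-carbon of this intermediate adds to the exocyclic CH2 of 9, forming the benzylic CH2–CH bond and rearomatising ring A; the enol then tautomerises to the acyl azolium, and the phenoxide attacks it through oxygen, closing the seven-membered lactone by a 7-exo-trig addition–elimination and releasing the carbene. The closest known reaction type is the carbene-catalysed enantioselective formal [4+3] annulation of enal homoenolates with ortho-quinone methides generated in situ, which gives 4-substituted benzoxepin-2-ones. The C4 stereocentre is set in the C–C bond-forming step by the aminoindanol backbone and N-mesityl group of the catalyst, which shield one face of the β-carbon of the E-configured homoenolate. The step needs attack through C-β and not through C-δ of the dienyl system or through C-α after β-protonation: the hydrogen bond between the enol OH and the quinone methide oxygen should hold the methide carbon over C-β, 9 offers a single unhindered electrophilic carbon, and the aprotic carbonate medium keeps β-protonation slow.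

**Step 7**
Reactants: 10 (4R)-6-(methoxymethoxy)-4-(prop-1-en-2-yl)-8-(triisopropylsilyloxy)-4,5-dihydro-1-benzoxepin-2(3H)-one
Product: 11 (4R)-6-(methoxymethoxy)-4-(prop-1-en-2-yl)-8-(triisopropylsilyloxy)-2,3,4,5-tetrahydro-1-benzoxepin-2-ol (both C2 epimers)
Conditions: i-Bu2AlH (1.1 equiv), CH2Cl2, −78 °C; aq. potassium sodium tartrate
Reagents that add atoms: none
Why: Partial reduction of a lactone to the lactol, the aluminium hemiacetal being stable at −78 °C as in the reduction of dihydrocoumarins; the stereocentre is β to the carbonyl and cannot epimerise.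

**Step 8**
Reactants: 11 (4R)-6-(methoxymethoxy)-4-(prop-1-en-2-yl)-8-(triisopropylsilyloxy)-2,3,4,5-tetrahydro-1-benzoxepin-2-ol
Product: 13 3-(methoxymethoxy)-2-[(2S)-5-methyl-2-(prop-1-en-2-yl)hex-4-en-1-yl]-5-(triisopropylsilyloxy)phenol, via hydroxy aldehyde 12 (not isolated)
Conditions: i-PrPPh3I (3.5 equiv), n-BuLi (3.4 equiv), THF, 0 °C; then 11, 0 °C → rt
Reagents that add atoms: isopropyltriphenylphosphonium iodide, CC(C)[P+](c1ccccc1)(c1ccccc1)c1ccccc1.[I-]
Why: Wittig olefination of a lactol through its open hydroxy aldehyde form with a non-stabilised ylide (the excess takes up the phenolic proton); the two identical methyl groups make alkene geometry irrelevant and ring opening frees the phenol.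

**Step 9**
Reactants: 13 3-(methoxymethoxy)-2-[(2S)-5-methyl-2-(prop-1-en-2-yl)hex-4-en-1-yl]-5-(triisopropylsilyloxy)phenol
Product: 14 {3,5-bis(methoxymethoxy)-4-[(2S)-5-methyl-2-(prop-1-en-2-yl)hex-4-en-1-yl]phenoxy}triisopropylsilane
Conditions: MOMCl, i-Pr2NEt, n-Bu4NI (cat.), CH2Cl2, 0 → 40 °C
Reagents that add atoms: chloromethyl methyl ether, COCCl
Why: MOM ether formation at the freed phenol, which makes the two oxygens flanking the lavandulyl group alike and leaves the silyl ether as the only differentiated oxygen.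

**Step 10**
Reactants: 14 {3,5-bis(methoxymethoxy)-4-[(2S)-5-methyl-2-(prop-1-en-2-yl)hex-4-en-1-yl]phenoxy}triisopropylsilane
Product: 15 3,5-bis(methoxymethoxy)-4-[(2S)-5-methyl-2-(prop-1-en-2-yl)hex-4-en-1-yl]phenol
Conditions: n-Bu4NF, THF, 0 °C
Reagents that add atoms: none
Why: Fluoride cleavage of an aryl silyl ether, which leaves MOM acetals and alkenes untouched and uncovers the oxygen that becomes O1 of the chromone.

**Step 11**
Reactants: 15 3,5-bis(methoxymethoxy)-4-[(2S)-5-methyl-2-(prop-1-en-2-yl)hex-4-en-1-yl]phenol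
Product: 16 2-iodo-3,5-bis(methoxymethoxy)-4-[(2S)-5-methyl-2-(prop-1-en-2-yl)hex-4-en-1-yl]phenol
Conditions: I2 (1.0 equiv), NaHCO3, THF/H2O, 0 °C
Reagents that add atoms: iodine, II
Why: Electrophilic aromatic iodination of a phenol under mild base; the two positions ortho to the hydroxyl are equivalent and the only free ring positions, and the phenoxide ring should react far faster with iodine than the two alkenes, which have no internal nucleophile.

**Step 12**
Reactants: 17 2,4-dihydroxybenzaldehyde
Product: 18 2,4-bis(methoxymethoxy)benzaldehyde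
Conditions: MOMCl (3 equiv), K2CO3, acetone, reflux
Reagents that add atoms: chloromethyl methyl ether, COCCl
Why: Twofold MOM ether formation under carbonate in refluxing acetone, forcing enough to etherify the chelated 2-hydroxyl as well.

**Step 13**
Reactants: 18 2,4-bis(methoxymethoxy)benzaldehyde
Product: 19 1-ethynyl-2,4-bis(methoxymethoxy)benzene
Conditions: dimethyl (1-diazo-2-oxopropyl)phosphonate, K2CO3, MeOH, rt
Reagents that add atoms: dimethyl (1-diazo-2-oxopropyl)phosphonate, COP(=O)(OC)C(=[N+]=[N-])C(C)=O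
Why: Ohira–Bestmann (Seyferth–Gilbert) homologation of an aryl aldehyde to the terminal alkyne under mild methoxide conditions that MOM ethers tolerate.

**Step 14**
Reactants: 16 2-iodo-3,5-bis(methoxymethoxy)-4-[(2S)-5-methyl-2-(prop-1-en-2-yl)hex-4-en-1-yl]phenol; 19 1-ethynyl-2,4-bis(methoxymethoxy)benzene
Product: 21 2-[2,4-bis(methoxymethoxy)phenyl]-5,7-bis(methoxymethoxy)-6-[(2S)-5-methyl-2-(prop-1-en-2-yl)hex-4-en-1-yl]-4H-chromen-4-one, via alkynyl ketone 20 (not isolated)
Conditions: CO (5 bar), PdCl2(dppf) (5 mol %), Et2NH, 80 °C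
Reagents that add atoms: carbon monoxide, [C-]#[O+]
Why: Palladium-catalysed carbonylative annulation of an ortho-iodophenol with a terminal alkyne: oxidative addition of zerovalent palladium to the C–I bond, CO insertion to the aroylpalladium species, copper-free alkynylation to ynone 20, then amine-mediated 6-endo closure (conjugate addition of Et2NH, attack of the phenol oxygen, loss of the amine) to the chromone rather than the aurone.

**Step 15**
Reactants: 21 2-[2,4-bis(methoxymethoxy)phenyl]-5,7-bis(methoxymethoxy)-6-[(2S)-5-methyl-2-(prop-1-en-2-yl)hex-4-en-1-yl]-4H-chromen-4-one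
Product: 22 2-(2,4-dihydroxyphenyl)-5,7-dihydroxy-6-[(2S)-5-methyl-2-(prop-1-en-2-yl)hex-4-en-1-yl]-4H-chromen-4-one
Conditions: 3 M aq. HCl, MeOH, 45 °C
Reagents that add atoms: none
Why: Acid-catalysed acetal cleavage (MOM removal) under dilute, mild conditions of the kind used on prenylated flavonoids, chosen to keep protonation of the two lavandulyl alkenes and their cyclisation onto the neighbouring phenols slow.

**Compound list**
1 | 2,4,6-trihydroxybenzaldehyde | O=Cc1c(O)cc(O)cc1O | starting material
2 | 2,6-dihydroxy-4-(triisopropylsilyloxy)benzaldehyde | O=Cc1c(O)cc(O[Si](C(C)C)(C(C)C)C(C)C)cc1O | intermediate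
3 | 2-hydroxy-6-(methoxymethoxy)-4-(triisopropylsilyloxy)benzaldehyde | O=Cc1c(O)cc(O[Si](C(C)C)(C(C)C)C(C)C)cc1OCOC | intermediate
4 | 2-(hydroxymethyl)-3-(methoxymethoxy)-5-(triisopropylsilyloxy)phenol | OCc1c(O)cc(O[Si](C(C)C)(C(C)C)C(C)C)cc1OCOC | intermediate
5 | 3-(methoxymethoxy)-2-[(4-methylbenzenesulfonyl)methyl]-5-(triisopropylsilyloxy)phenol | Cc1ccc(cc1)S(=O)(=O)Cc1c(O)cc(O[Si](C(C)C)(C(C)C)C(C)C)cc1OCOC | intermediate
6 | methacrolein | C=C(C)C=O | starting material
7 | (triphenylphosphoranylidene)acetaldehyde | O=CC=P(c1ccccc1)(c1ccccc1)c1ccccc1 | starting material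
8 | (2E)-4-methylpenta-2,4-dienal | C=C(C)/C=C/C=O | intermediate
9 | 5-(methoxymethoxy)-6-methylidene-3-(triisopropylsilyloxy)cyclohexa-2,4-dien-1-one (ortho-quinone methide) | C=C1C(=O)C=C(O[Si](C(C)C)(C(C)C)C(C)C)C=C1OCOC | intermediate
10 | (4R)-6-(methoxymethoxy)-4-(prop-1-en-2-yl)-8-(triisopropylsilyloxy)-4,5-dihydro-1-benzoxepin-2(3H)-one | C=C(C)[C@H]1CC(=O)Oc2cc(O[Si](C(C)C)(C(C)C)C(C)C)cc(OCOC)c2C1 | intermediate
11 | (4R)-6-(methoxymethoxy)-4-(prop-1-en-2-yl)-8-(triisopropylsilyloxy)-2,3,4,5-tetrahydro-1-benzoxepin-2-ol (both C2 epimers) | C=C(C)[C@H]1CC(O)Oc2cc(O[Si](C(C)C)(C(C)C)C(C)C)cc(OCOC)c2C1 | intermediate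
12 | (3R)-3-{[2-hydroxy-6-(methoxymethoxy)-4-(triisopropylsilyloxy)phenyl]methyl}-4-methylpent-4-enal | C=C(C)[C@@H](CC=O)Cc1c(O)cc(O[Si](C(C)C)(C(C)C)C(C)C)cc1OCOC | intermediate
13 | 3-(methoxymethoxy)-2-[(2S)-5-methyl-2-(prop-1-en-2-yl)hex-4-en-1-yl]-5-(triisopropylsilyloxy)phenol | C=C(C)[C@@H](CC=C(C)C)Cc1c(O)cc(O[Si](C(C)C)(C(C)C)C(C)C)cc1OCOC | intermediate
14 | {3,5-bis(methoxymethoxy)-4-[(2S)-5-methyl-2-(prop-1-en-2-yl)hex-4-en-1-yl]phenoxy}triisopropylsilane | C=C(C)[C@@H](CC=C(C)C)Cc1c(OCOC)cc(O[Si](C(C)C)(C(C)C)C(C)C)cc1OCOC | intermediate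
15 | 3,5-bis(methoxymethoxy)-4-[(2S)-5-methyl-2-(prop-1-en-2-yl)hex-4-en-1-yl]phenol | C=C(C)[C@@H](CC=C(C)C)Cc1c(OCOC)cc(O)cc1OCOC | intermediate
16 | 2-iodo-3,5-bis(methoxymethoxy)-4-[(2S)-5-methyl-2-(prop-1-en-2-yl)hex-4-en-1-yl]phenol | C=C(C)[C@@H](CC=C(C)C)Cc1c(OCOC)cc(O)c(I)c1OCOC | intermediate
17 | 2,4-dihydroxybenzaldehyde | O=Cc1ccc(O)cc1O | starting material
18 | 2,4-bis(methoxymethoxy)benzaldehyde | O=Cc1ccc(OCOC)cc1OCOC | intermediate
19 | 1-ethynyl-2,4-bis(methoxymethoxy)benzene | C#Cc1ccc(OCOC)cc1OCOC | intermediate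
20 | 3-[2,4-bis(methoxymethoxy)phenyl]-1-{6-hydroxy-2,4-bis(methoxymethoxy)-3-[(2S)-5-methyl-2-(prop-1-en-2-yl)hex-4-en-1-yl]phenyl}prop-2-yn-1-one | C=C(C)[C@@H](CC=C(C)C)Cc1c(OCOC)cc(O)c(C(=O)C#Cc2ccc(OCOC)cc2OCOC)c1OCOC | intermediate
21 | 2-[2,4-bis(methoxymethoxy)phenyl]-5,7-bis(methoxymethoxy)-6-[(2S)-5-methyl-2-(prop-1-en-2-yl)hex-4-en-1-yl]-4H-chromen-4-one | C=C(C)[C@@H](CC=C(C)C)Cc1c(OCOC)cc2oc(-c3ccc(OCOC)cc3OCOC)cc(=O)c2c1OCOC | intermediate
22 | 2-(2,4-dihydroxyphenyl)-5,7-dihydroxy-6-[(2S)-5-methyl-2-(prop-1-en-2-yl)hex-4-en-1-yl]-4H-chromen-4-one | C=C(C)[C@@H](CC=C(C)C)Cc1c(O)cc2oc(-c3ccc(O)cc3O)cc(=O)c2c1O | target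

**Step count**
Total: 15 steps. Longest linear sequence: 12 steps (steps 1–4, 6–11, 14 and 15, from 2,4,6-trihydroxybenzaldehyde).

**Steps most likely to fail**

Step 6. The dienyl Breslow intermediate may react through its remote δ-carbon instead of C-β. Other failure modes are β-protonation diverting the acyl azolium to a six-membered annulation or to simple phenol acylation, self-condensation of the electron-rich quinone methide, and insufficient facial selectivity. The fallback sets out from sulfone 5 and comes back at lactone 10, and it builds the same lactone with the stereocentre set by rhodium instead of the carbene. Vinylmagnesium bromide (2.5 equiv, THF, −78 → 0 °C) releases the quinone methide from 5 and adds to it, giving 3-(methoxymethoxy)-2-(prop-2-en-1-yl)-5-(triisopropylsilyloxy)phenol F1. Acryloyl chloride and Et3N convert this into 3-(methoxymethoxy)-2-(prop-2-en-1-yl)-5-(triisopropylsilyloxy)phenyl prop-2-enoate F2. Ring-closing metathesis with the second-generation Grubbs catalyst RuCl2(=CHPh)(PCy3)(H2IMes) in dilute CH2Cl2 at 40 °C should close 6-(methoxymethoxy)-8-(triisopropylsilyloxy)-1-benzoxepin-2(5H)-one F3. A rhodium-catalysed asymmetric conjugate addition of isopropenylboronic acid pinacol ester ([Rh(OH)(cod)]2 with BINAP, dioxane/H2O, 35 °C), using the ligand antipode that gives the 4R configuration, then delivers 10.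

Step 14. Direct alkynylation without CO uptake (leading on to a benzofuran), 5-exo closure to the aurone, or slow oxidative addition at the hindered, electron-rich iodide may take over. The fallback sets out from iodophenol 16 and alkyne 19 and comes back at flavone 21, assembling the ynone without palladium or CO. The phenol of 16 is resilylated (i-Pr3SiOTf, 2,6-lutidine) to {2-iodo-3,5-bis(methoxymethoxy)-4-[(2S)-5-methyl-2-(prop-1-en-2-yl)hex-4-en-1-yl]phenoxy}triisopropylsilane F4. Alkyne 19 is lithiated (n-BuLi, THF, −78 °C) and acylated with N-methoxy-N-methylcarbamoyl chloride to give 3-[2,4-bis(methoxymethoxy)phenyl]-N-methoxy-N-methylprop-2-ynamide F5. Iodine–magnesium exchange on F4 (i-PrMgCl·LiCl, THF, 0 °C → rt) and addition to the Weinreb amide should give 3-[2,4-bis(methoxymethoxy)phenyl]-1-{2,4-bis(methoxymethoxy)-3-[(2S)-5-methyl-2-(prop-1-en-2-yl)hex-4-en-1-yl]-6-(triisopropylsilyloxy)phenyl}prop-2-yn-1-one F6. Desilylation with n-Bu4NF followed by Et2NH in EtOH closes the chromone 6-endo to 21.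

Step 4. The cation or quinone methide formed from the very electron-rich salicyl alcohol may alkylate a second aromatic ring (diarylmethane formation) faster than the sulfinate traps it, and the MOM acetal may be lost under the acid. The fallback sets out from aldehyde 3 and comes back at sulfone 5, and it never passes through the free benzylic alcohol. Reductive amination of 3 (Me2NH, NaBH(OAc)3, 1,2-dichloroethane, rt) gives the stable Mannich base 2-[(dimethylamino)methyl]-3-(methoxymethoxy)-5-(triisopropylsilyloxy)phenol F7. Methyl iodide in MeCN quaternises it to [2-hydroxy-6-(methoxymethoxy)-4-(triisopropylsilyloxy)phenyl]methyl-trimethylammonium iodide F8. Warming F8 with sodium p-toluenesulfinate in MeCN/H2O (50 °C) releases the quinone methide slowly in the presence of excess sulfinate and should give 5.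

**Further compounds**
F1 | step 6 | 3-(methoxymethoxy)-2-(prop-2-en-1-yl)-5-(triisopropylsilyloxy)phenol | C=CCc1c(O)cc(O[Si](C(C)C)(C(C)C)C(C)C)cc1OCOC
F2 | step 6 | 3-(methoxymethoxy)-2-(prop-2-en-1-yl)-5-(triisopropylsilyloxy)phenyl prop-2-enoate | C=CCc1c(OC(=O)C=C)cc(O[Si](C(C)C)(C(C)C)C(C)C)cc1OCOC
F3 | step 6 | 6-(methoxymethoxy)-8-(triisopropylsilyloxy)-1-benzoxepin-2(5H)-one | O=C1C=CCc2c(OCOC)cc(O[Si](C(C)C)(C(C)C)C(C)C)cc2O1
F4 | step 14 | {2-iodo-3,5-bis(methoxymethoxy)-4-[(2S)-5-methyl-2-(prop-1-en-2-yl)hex-4-en-1-yl]phenoxy}triisopropylsilane | C=C(C)[C@@H](CC=C(C)C)Cc1c(OCOC)cc(O[Si](C(C)C)(C(C)C)C(C)C)c(I)c1OCOC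
F5 | step 14 | 3-[2,4-bis(methoxymethoxy)phenyl]-N-methoxy-N-methylprop-2-ynamide | CON(C)C(=O)C#Cc1ccc(OCOC)cc1OCOC
F6 | step 14 | 3-[2,4-bis(methoxymethoxy)phenyl]-1-{2,4-bis(methoxymethoxy)-3-[(2S)-5-methyl-2-(prop-1-en-2-yl)hex-4-en-1-yl]-6-(triisopropylsilyloxy)phenyl}prop-2-yn-1-one | C=C(C)[C@@H](CC=C(C)C)Cc1c(OCOC)cc(O[Si](C(C)C)(C(C)C)C(C)C)c(C(=O)C#Cc2ccc(OCOC)cc2OCOC)c1OCOC
F7 | step 4 | 2-[(dimethylamino)methyl]-3-(methoxymethoxy)-5-(triisopropylsilyloxy)phenol | CN(C)Cc1c(O)cc(O[Si](C(C)C)(C(C)C)C(C)C)cc1OCOC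
F8 | step 4 | [2-hydroxy-6-(methoxymethoxy)-4-(triisopropylsilyloxy)phenyl]methyl-trimethylammonium iodide | C[N+](C)(C)Cc1c(O)cc(O[Si](C(C)C)(C(C)C)C(C)C)cc1OCOC.[I-]
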